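The ring is numbered C1 (epoxide carbon bearing the side chain), C2 (CHOH), C3 (heptenyl), C4 (CH2OH), C5 (CHOH), C6 (epoxide CH). C4 carries a carbon and C1 an oxygen, para to each other: the imprint of the C(=O)–O bridge of a 2-pyrone cycloadduct. The ring is therefore cut at C4–C5 and C6–C1: an inverse-demand Diels–Alder reaction of an enantiopure 3-sulfinyl-4-heptenyl-6-allyl-2-pyrone with a (Z)-2-bromovinyl ether forms both bonds and encodes all four stereocentres. The temporary lactone bridge is then opened, its alkoxide displaces bromide to give the epoxide, and a [2,3] shift of the sulfoxide delivers the C2 hydroxyl and the C3=C4 alkene.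

Key step: step 6

Remark on the chemistry: the facial sense of the cycloaddition is assigned from the chelate model (ZnBr2 bridging S=O and the lactone C=O, dienophile anti to p-tolyl); on this basis the (R)-configured sulfinylpyrone 10 is required. The sulfur geometry is the same from 3 to 16; its descriptor changes from S to R at 7 only through CIP priorities.

Step 1
Reactants: 1 (1S,2R,5S)-(+)-menthyl (R)-p-toluenesulfinate; 2 tert-butyl acetate
Product: 3 tert-butyl (S)-2-(p-tolylsulfinyl)acetate
Conditions: 2, LiN(i-Pr)2 (2 equiv each), THF, −78 °C; then 1, −78 → 0 °C; aq. NH4Cl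
Reagents that add atoms: none
Why: Andersen-type sulfinyl transfer, in which the ester enolate displaces menthoxide at sulfur with inversion, so the (R)-sulfinate should give the (S)-sulfinyl ester (the second equivalent of enolate absorbs the acidity of the product).

Step 2
Reactants: 3 tert-butyl (S)-2-(p-tolylsulfinyl)acetate; 4 (E)-oct-2-enoic acid
Product: 7 tert-butyl (2E,4E)-2-[(R)-p-tolylsulfinyl]-3-(trifluoromethylsulfonyloxy)deca-2,4-dienoate (triflate cis to CO2t-Bu), via acid chloride 5 (not isolated), via lithium enolate 6 (not isolated)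
Conditions: 4, (COCl)2, DMF (cat.), CH2Cl2, 0 → 23 °C, evaporate; 3, LiN(SiMe3)2 (2.1 equiv), THF, −78 °C, add 5; then N-(5-chloropyridin-2-yl)-bis(trifluoromethanesulfonimide), −78 → 23 °C
Reagents that add atoms: N-(5-chloropyridin-2-yl)-bis(trifluoromethanesulfonimide), FC(F)(F)S(=O)(=O)N(c1ccc(Cl)cn1)S(=O)(=O)C(F)(F)F
Why: Claisen-type C-acylation of the α-sulfinyl ester enolate followed by O-triflation of the β-keto ester enolate, in which lithium bridging the enolate oxygen and the ester carbonyl should place the triflate cis to the ester; the sulfur centre is untouched.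

Step 3
Reactants: 7 enol triflate; 8 pent-1-en-4-yne
Product: 9 tert-butyl (2E,4E)-3-(pent-4-en-1-yn-1-yl)-2-[(R)-p-tolylsulfinyl]deca-2,4-dienoate (alkyne cis to CO2t-Bu)
Conditions: Pd(PPh3)2Cl2 (5 mol %), CuI (10 mol %), i-Pr2NEt, THF, 0 → 23 °C
Reagents that add atoms: none
Why: Sonogashira coupling of the activated enol triflate proceeds with retention of alkene geometry, so the alkyne should end up cis to the ester as the lactonisation requires.

Step 4
Reactants: 9 dienynoate
Product: 10 6-allyl-4-[(E)-hept-1-en-1-yl]-3-[(R)-p-tolylsulfinyl]-2H-pyran-2-one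
Conditions: Ph3PAuNTf2 (5 mol %), CH2Cl2, 23 °C
Reagents that add atoms: none
Why: Gold-catalysed 6-endo-dig attack of the ester carbonyl oxygen on the activated alkyne (its distal carbon is polarised by conjugation with the sulfinyl acrylate), loss of isobutene and protodeauration should give the 2-pyrone; the sulfoxide lies trans to the alkyne and cannot intervene.

Step 5
Reactants: 11 4-methoxybenzyl alcohol; 12 1,2-dibromoethylene (cis/trans mixture)
Product: 14 (Z)-1-{[(2-bromovinyl)oxy]methyl}-4-methoxybenzene, via bromoacetylene 13 (not isolated)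
Conditions: KH (1.2 equiv), THF, 0 °C; then 12 (2.5 equiv), 0 → 23 °C
Reagents that add atoms: none
Why: Elimination–addition, in which the alkoxide dehydrobrominates 12 to bromoacetylene and then adds to it in the trans sense (alkoxide-catalysed), which should give the Z-β-bromovinyl ether.

Step 6
Reactants: 10 (R)-sulfinylpyrone; 14 (Z)-2-bromovinyl PMB ether
Product: 15 1-allyl-6-endo-bromo-8-[(E)-hept-1-enyl]-5-endo-(4-methoxybenzyloxy)-4-[(R)-p-tolylsulfinyl]-2-oxabicyclo[2.2.2]oct-7-en-3-one (Br and OPMB cis to each other, syn to the alkene bridge and anti to the lactone bridge)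
Conditions: ZnBr2 (1.1 equiv), 14 (3 equiv), 4 Å molecular sieves, CH2Cl2, −40 → 0 °C
Reagents that add atoms: none
Why: Inverse-electron-demand [4+2] cycloaddition of the electron-poor pyrone diene (activated by the sulfinyl group and by ZnBr2 bridging S=O and the lactone C=O) with the enol ether, concerted but asynchronous with the nucleophilic CHBr carbon leading onto pyrone C-6; the closest known reaction type is the cycloaddition of 3-sulfinyl- and 3-sulfonyl-2-pyrones with vinyl ethers. It closes the carbocycle (ring C1–C6 of the target) in an intermolecular [4+2] mode and gives a bicyclic lactone whose C(=O)–O bridge is a temporary ring. Polarisation directs the OPMB carbon to the sulfinyl-bearing pyrone C-3 and the CHBr carbon to C-6, so the new bonds are C4–C5 and C6–C1 of the target. The two bridgehead centres are set by approach anti to the p-tolyl group of the chelated (R)-sulfoxide; the OPMB and Br centres are set cis by the Z geometry of 14 and endo by the usual endo preference of alkoxy dienophiles. The step needs the ring diene to react in preference to the exocyclic 4-alkenyl diene and the Z geometry to be transmitted, which the fixed s-cis ring diene, the electrophilicity of C-6 and low temperature in CH2Cl2 should secure.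

Step 7
Reactants: 15 cycloadduct
Product: 18 methyl (1S,2R,5S,6R)-1-allyl-3-[(E)-hept-1-enyl]-2-hydroxy-5-(4-methoxybenzyloxy)-7-oxabicyclo[4.1.0]hept-3-ene-4-carboxylate, via epoxy sulfoxide 16 (not isolated), via sulfenate ester 17 (not isolated)
Conditions: NaOMe (1.05 equiv), MeOH–THF, −20 → 0 °C; then Et2NH (5 equiv), 23 °C
Reagents that add atoms: sodium methoxide, [Na+].[O-]C
Why: Methanolysis of the strained, sulfinyl-activated lactone frees the C1 alkoxide, which displaces the trans bromide at C6 with inversion (Williamson-type epoxide closure); the now monocyclic allylic sulfoxide undergoes the Mislow–Evans [2,3] shift, which should move oxygen suprafacially from the C4 sulfur to C2 on the face trans to the epoxide and shift the alkene to C3=C4, and Et2NH cleaves the sulfenate.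

Step 8
Reactants: 18 PMB ether
Product: 19 methyl (1S,2R,5S,6R)-1-allyl-3-[(E)-hept-1-enyl]-2,5-dihydroxy-7-oxabicyclo[4.1.0]hept-3-ene-4-carboxylate
Conditions: DDQ (1.3 equiv), CH2Cl2–pH 7 buffer (10:1), 0 °C
Reagents that add atoms: none
Why: Oxidative cleavage of the PMB ether by DDQ through the benzylic oxocarbenium ion, which water hydrolyses; the electron-poor dienoate, the epoxide and the secondary alcohols should be inert and no stereocentre is touched.

Step 9
Reactants: 19 allyl diol ester; 20 methacrylic acid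
Product: 21 (E)-4-[(1S,2R,5S,6R)-3-[(E)-hept-1-enyl]-2,5-dihydroxy-4-(methoxycarbonyl)-7-oxabicyclo[4.1.0]hept-3-en-1-yl]-2-methylbut-2-enoic acid
Conditions: second-generation Grubbs catalyst RuCl2(=CHPh)(PCy3)(H2IMes) (5 mol %), 20 (5 equiv), CH2Cl2, 40 °C
Reagents that add atoms: none
Why: Olefin cross-metathesis of the terminal allyl group with the 1,1-disubstituted acrylic partner should give the trisubstituted E-enoic acid under thermodynamic control, while the tetrasubstituted and ester-deactivated alkenes of the dienoate are left alone.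

Step 10
Reactants: 21 acid ester
Product: 22 (E)-4-[(1S,2R,5S,6R)-3-[(E)-hept-1-enyl]-2,5-dihydroxy-4-(hydroxymethyl)-7-oxabicyclo[4.1.0]hept-3-en-1-yl]-2-methylbut-2-enoic acid (target)
Conditions: i-Bu2AlH (7 equiv), CH2Cl2–THF, −78 °C; MeOH, then aq. potassium sodium tartrate, pH 4
Reagents that add atoms: none
Why: i-Bu2AlH reduces the methyl dienoate in the 1,2 sense to the primary allylic alcohol at −78 °C, whereas the carboxylic acid is deprotonated to an aluminium carboxylate that should not be reduced at this temperature, and the epoxide is untouched.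

Compound list
1 | (1S,2R,5S)-(+)-menthyl (R)-p-toluenesulfinate | CC(C)[C@H]1CC[C@H](C)C[C@@H]1O[S@@](=O)c1ccc(C)cc1 | starting material
2 | tert-butyl acetate | CC(=O)OC(C)(C)C | starting material
3 | tert-butyl (S)-2-(p-tolylsulfinyl)acetate | CC(C)(C)OC(=O)C[S@](=O)c1ccc(C)cc1 | intermediate
4 | (E)-oct-2-enoic acid | CCCCC/C=C/C(=O)O | starting material
5 | (E)-oct-2-enoyl chloride | CCCCC/C=C/C(=O)Cl | intermediate
6 | lithium enolate of tert-butyl (E)-3-oxo-2-(p-tolylsulfinyl)dec-4-enoate (O–Li cis to the ester) | CC(C)(C)OC(=O)/C(=C(\[O-])/C=C/CCCCC)[S@](=O)c1ccc(C)cc1.[Li+] | intermediate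
7 | tert-butyl (2E,4E)-2-[(R)-p-tolylsulfinyl]-3-(trifluoromethylsulfonyloxy)deca-2,4-dienoate | CC(C)(C)OC(=O)/C(=C(\OS(=O)(=O)C(F)(F)F)/C=C/CCCCC)[S@](=O)c1ccc(C)cc1 | intermediate
8 | pent-1-en-4-yne | C=CCC#C | starting material
9 | tert-butyl (2E,4E)-3-(pent-4-en-1-yn-1-yl)-2-[(R)-p-tolylsulfinyl]deca-2,4-dienoate | CC(C)(C)OC(=O)/C(=C(\C#CCC=C)/C=C/CCCCC)[S@](=O)c1ccc(C)cc1 | intermediate
10 | 6-allyl-4-[(E)-hept-1-en-1-yl]-3-[(R)-p-tolylsulfinyl]-2H-pyran-2-one | O=C1OC(CC=C)=CC(/C=C/CCCCC)=C1[S@](=O)c1ccc(C)cc1 | intermediate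
11 | 4-methoxybenzyl alcohol | COc1ccc(CO)cc1 | starting material
12 | 1,2-dibromoethylene (cis/trans mixture) | BrC=CBr | starting material
13 | bromoacetylene | BrC#C | intermediate
14 | (Z)-1-{[(2-bromovinyl)oxy]methyl}-4-methoxybenzene | COc1ccc(CO/C=C\Br)cc1 | intermediate
15 | bicyclic lactone adduct (bridgehead sulfoxide and allyl; OPMB and Br endo and cis; sulfur R) | O=C1O[C@@]2(CC=C)C=C(/C=C/CCCCC)[C@]1([S@](=O)c3ccc(C)cc3)[C@H](OCc4ccc(OC)cc4)[C@@H]2Br | intermediate
16 | methyl 1-allyl-3-[(E)-hept-1-enyl]-5-(4-methoxybenzyloxy)-4-[(R)-p-tolylsulfinyl]-7-oxabicyclo[4.1.0]hept-2-ene-4-carboxylate (sulfinyl and OPMB on the face opposite to the epoxide oxygen) | COC(=O)[C@]1([S@](=O)c2ccc(C)cc2)C(/C=C/CCCCC)=C[C@]3(CC=C)O[C@@H]3[C@H]1OCc1ccc(OC)cc1 | intermediate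
17 | methyl 1-allyl-3-[(E)-hept-1-enyl]-5-(4-methoxybenzyloxy)-2-[(p-tolylsulfanyl)oxy]-7-oxabicyclo[4.1.0]hept-3-ene-4-carboxylate (O–S and OPMB trans to the epoxide) | CCCCC/C=C/C1=C(C(=O)OC)[C@H](OCc3ccc(OC)cc3)[C@H]2O[C@@]2(CC=C)[C@@H]1OSc1ccc(C)cc1 | intermediate
18 | methyl (1S,2R,5S,6R)-1-allyl-3-[(E)-hept-1-enyl]-2-hydroxy-5-(4-methoxybenzyloxy)-7-oxabicyclo[4.1.0]hept-3-ene-4-carboxylate | CCCCC/C=C/C1=C(C(=O)OC)[C@H](OCc3ccc(OC)cc3)[C@H]2O[C@@]2(CC=C)[C@@H]1O | intermediate
19 | methyl (1S,2R,5S,6R)-1-allyl-3-[(E)-hept-1-enyl]-2,5-dihydroxy-7-oxabicyclo[4.1.0]hept-3-ene-4-carboxylate | CCCCC/C=C/C1=C(C(=O)OC)[C@H](O)[C@H]2O[C@@]2(CC=C)[C@@H]1O | intermediate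
20 | methacrylic acid | C=C(C)C(=O)O | starting material
21 | (E)-4-[(1S,2R,5S,6R)-3-[(E)-hept-1-enyl]-2,5-dihydroxy-4-(methoxycarbonyl)-7-oxabicyclo[4.1.0]hept-3-en-1-yl]-2-methylbut-2-enoic acid | CCCCC/C=C/C1=C(C(=O)OC)[C@H](O)[C@H]2O[C@@]2(C/C=C(\C)C(=O)O)[C@@H]1O | intermediate
22 | (E)-4-[(1S,2R,5S,6R)-3-[(E)-hept-1-enyl]-2,5-dihydroxy-4-(hydroxymethyl)-7-oxabicyclo[4.1.0]hept-3-en-1-yl]-2-methylbut-2-enoic acid (both hydroxyls trans to the epoxide oxygen) | CCCCC/C=C/C1=C(CO)[C@H](O)[C@H]2O[C@@]2(C/C=C(\C)C(=O)O)[C@@H]1O | target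

Total step count: 10. Longest linear sequence: 9 steps (1, 2, 3, 4, 6, 7, 8, 9, 10); step 5 is a one-step side branch.

Steps most likely to fail

Step 6. Facial discrimination by the sulfinyl group may be insufficient or reversed (addition through a non-chelated rotamer, or syn to p-tolyl), and bond formation at the fully substituted pyrone C-6 may be slow, so that the adduct with the wrong absolute carbon configuration predominates. The fallback uses the sulfur antipode and sets out from 2 with commercial (1R,2S,5R)-(−)-menthyl (S)-p-toluenesulfinate. As in step 1 this gives tert-butyl (R)-2-(p-tolylsulfinyl)acetate F1. Acylation with 5 gives the lithium enolate F2 and, after triflation, the enol triflate F3. Sonogashira coupling with 8 gives the dienynoate F4, and gold-catalysed lactonisation gives the (S)-sulfinylpyrone F5. Cycloaddition with 14 should then give, through the same reversed preference, the adduct with the carbon stereocentres of 15 and the opposite sulfur configuration F6. Methanolysis and epoxide closure give the epoxy sulfoxide F7, whose [2,3] shift erases the sulfur stereocentre and gives 17, where the route is rejoined.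

Step 2. Geometric control in the O-triflation may be lost: lithium may bridge the enolate oxygen to the sulfinyl oxygen in place of the ester carbonyl, which would put the triflate, and later the alkyne, trans to the ester so that step 4 cannot lactonise. Triflation of the doubly stabilised enolate may also be sluggish. The fallback sets no alkene geometry and sets out from 8 and 3. Lithiation of 8 (n-BuLi) and carboxylation with methyl chloroformate give methyl hex-5-en-2-ynoate F8. Claisen condensation of the lithium enolate of 3 with F8 gives tert-butyl 3-oxo-2-[(S)-p-tolylsulfinyl]oct-7-en-4-ynoate F9. 6-Endo cyclisation of the ester carbonyl onto the ynone (Ph3PAuNTf2, AcOH–MeCN) with loss of isobutene gives 6-allyl-4-hydroxy-3-[(R)-p-tolylsulfinyl]-2H-pyran-2-one F10. Triflation (N-phenyl-bis(trifluoromethanesulfonimide), Et3N) gives the 4-triflate F11. Suzuki–Miyaura coupling with commercial (E)-hept-1-enylboronic acid (Pd(PPh3)4, K3PO4, THF–H2O) returns to the route at 10.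

Step 10. Hydride transfer to the aluminium carboxylate of the side chain may compete with reduction of the hindered, deactivated ring ester, giving over-reduced material. The fallback changes the order so that no acid is present during the reduction and sets out from 19. Reduction with i-Bu2AlH (−78 °C) gives the allyl triol (1S,2R,5S,6R)-1-allyl-3-[(E)-hept-1-enyl]-4-(hydroxymethyl)-7-oxabicyclo[4.1.0]hept-3-ene-2,5-diol F12. Cross-metathesis of F12 with 20 (second-generation Grubbs catalyst) installs the acid last and arrives directly at 22.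

Further compounds
F1 | step 6 | tert-butyl (R)-2-(p-tolylsulfinyl)acetate | CC(C)(C)OC(=O)C[S@@](=O)c1ccc(C)cc1
F2 | step 6 | lithium enolate of tert-butyl (E)-3-oxo-2-(p-tolylsulfinyl)dec-4-enoate, sulfur antipode of 6 | CC(C)(C)OC(=O)/C(=C(\[O-])/C=C/CCCCC)[S@@](=O)c1ccc(C)cc1.[Li+]
F3 | step 6 | tert-butyl (2E,4E)-2-[(S)-p-tolylsulfinyl]-3-(trifluoromethylsulfonyloxy)deca-2,4-dienoate | CC(C)(C)OC(=O)/C(=C(\OS(=O)(=O)C(F)(F)F)/C=C/CCCCC)[S@@](=O)c1ccc(C)cc1
F4 | step 6 | tert-butyl (2E,4E)-3-(pent-4-en-1-yn-1-yl)-2-[(S)-p-tolylsulfinyl]deca-2,4-dienoate | CC(C)(C)OC(=O)/C(=C(\C#CCC=C)/C=C/CCCCC)[S@@](=O)c1ccc(C)cc1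
F5 | step 6 | 6-allyl-4-[(E)-hept-1-en-1-yl]-3-[(S)-p-tolylsulfinyl]-2H-pyran-2-one | O=C1OC(CC=C)=CC(/C=C/CCCCC)=C1[S@@](=O)c1ccc(C)cc1
F6 | step 6 | bicyclic lactone adduct with the carbon stereocentres of 15 and the opposite sulfur configuration | O=C1O[C@@]2(CC=C)C=C(/C=C/CCCCC)[C@]1([S@@](=O)c3ccc(C)cc3)[C@H](OCc4ccc(OC)cc4)[C@@H]2Br
F7 | step 6 | epoxy sulfoxide with the carbon stereocentres of 16 and the opposite sulfur configuration | COC(=O)[C@]1([S@@](=O)c2ccc(C)cc2)C(/C=C/CCCCC)=C[C@]3(CC=C)O[C@@H]3[C@H]1OCc1ccc(OC)cc1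
F8 | step 2 | methyl hex-5-en-2-ynoate | COC(=O)C#CCC=C
F9 | step 2 | tert-butyl 3-oxo-2-[(S)-p-tolylsulfinyl]oct-7-en-4-ynoate | CC(C)(C)OC(=O)C([S@](=O)c1ccc(C)cc1)C(=O)C#CCC=C
F10 | step 2 | 6-allyl-4-hydroxy-3-[(R)-p-tolylsulfinyl]-2H-pyran-2-one | O=C1OC(CC=C)=CC(O)=C1[S@](=O)c1ccc(C)cc1
F11 | step 2 | 6-allyl-2-oxo-3-[(R)-p-tolylsulfinyl]-2H-pyran-4-yl trifluoromethanesulfonate | O=C1OC(CC=C)=CC(OS(=O)(=O)C(F)(F)F)=C1[S@](=O)c1ccc(C)cc1
F12 | step 10 | (1S,2R,5S,6R)-1-allyl-3-[(E)-hept-1-enyl]-4-(hydroxymethyl)-7-oxabicyclo[4.1.0]hept-3-ene-2,5-diol | CCCCC/C=C/C1=C(CO)[C@H](O)[C@H]2O[C@@]2(CC=C)[C@@H]1O
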